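## Structural features

The target is a depside with no stereocentre: two benzene rings joined only by one aryl ester, whose carbonyl carbon sits on ring A C1 and whose oxygen sits on ring B C4'. Ring A carries methoxy groups on C2 and C4 and a pentyl chain on C6. Ring B carries the free carboxyl on C1', a methoxy group on C2' and a propyl chain on C6'. The fragile groups are the aryl ester, which is an activated acyl donor, and the ring B carboxyl, which must be unmasked last and without nucleophiles. The real difficulty is the ester itself: its acid partner is a benzoic acid with both ortho positions occupied, and its phenol partner is made weakly nucleophilic by a para carboxyl. The feature exploited is the acetate-type pattern of ring A (carbonyl on C1, oxygens on C2 and C4, alkyl on C6). Ring A C1 to C6 map onto C2 to C7 of a 3,5,7-trioxododecanoate, so the C1–C6 bond can be made by an aldol reaction after the ester to ring B O4' already exists. In this mapping the chain C3 and C5 oxygens become the ring A C2 and C4 hydroxyls and chain C8 to C12 become the pentyl group, so the constitutions of 12 and 14 are consistent with each other and with 16.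

## Logic of the disconnections

**16 to 15.** The O–C(CH3)3 bond of a tert-butyl ester is placed on the ring B carboxyl. A free acid would be alkylated in the etherification and would interfere with every base-mediated step. The gain is one acidic function fewer throughout. The demand is an acidolysis that leaves the aryl ester and the aryl methyl ethers untouched.

**15 to 14.** The two O–CH3 bonds on ring A C2 and C4 are cut. These oxygens are the former chain carbonyl oxygens, so they appear as free hydroxyls after ring formation. The gain is a return to the direct aromatization product. The demand is complete O-methylation, including the hydroxyl chelated to the ester carbonyl, without acyl transfer from the depside.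

**14 to 12 (through 13).** The ring A C1–C6 bond is cut, which is the chain C2–C7 bond. Ring A dissolves into an open triketo ester, and the hindered benzoate becomes an unhindered β-keto ester. The demand is that the carbon-to-carbon aldol mode beats every pathway that attacks the ester carbonyl and expels the ring B aryloxide. A further demand is that the base and acid used spare both the aryl ester and the tert-butyl ester.

**12 to 10 and 5 (through 11).** The acyl C–O(aryl) bond is cut. The acyl part is an acylketene released from a dioxinone by loss of acetone, and the phenol adds to it. The gain is two fragments of similar size and an ester bond formed at a carbon with no ortho neighbours. The demand is that bimolecular capture by a moderately nucleophilic phenol outpaces internal capture by the enolized diketone, under strictly dry conditions.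

**10 to 7 and 9.** The bond between the terminal side-chain carbon and the hexanoyl carbonyl is cut (chain C6–C7 of 12). The forward step is acylation of the dianion of 7 at its terminal carbon. The demand is single acylation, which an N-methoxy-N-methyl amide secures through its stable tetrahedral adduct.

**9 to 8.** The amide C–N bond is cut, a routine acylation of the hydroxylamine.

**7 to 6.** The bond between the ring-attached methylene and the acetyl carbonyl is cut (chain C4–C5 of 12). The forward step is γ-acylation of the dienolate of 6. The demand is excess dienolate, because the product is the stronger acid.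

**5 to 3 (through 4).** The ring B C4'–O bond is cut. C4' is the only ring position of 3 with no ortho substituent, so sterically governed C–H borylation followed by oxidation can place the oxygen there. The gain is that the 2'-methoxy group comes differentiated from the start and no ring B hydroxyl ever needs selective protection. The demand is regiocontrol by sterics alone.

**3 to 2.** The bond between the benzylic carbon and the ethyl group of the propyl chain is cut. The forward step is lateral lithiation of the ortho-methyl group and alkylation. The demand is monoalkylation and no self-condensation, which the tert-butyl ester helps to secure.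

**2 to 1.** The O–C(CH3)3 ester bond is cut. Because both ortho positions are occupied, the forward step must alkylate the carboxyl oxygen and not attack the carbonyl carbon.

## Other disconnections considered

**Alternative 1:** The cut goes through ring B at C1'–C6' and C2'–C3', so ring B is built from the malonate A1 and the enone A2.

- **Forward key step:** Under a hydride base, conjugate addition would set C1'–C6'. Claisen closure of the methyl ketone enolate onto one benzyl ester would set C2'–C3' and give the cyclohexanedione A3. Its trans stereocentres are irrelevant, because dehydrogenation to the resorcylate A4 removes them.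
- **In favour:** Bulk starting materials, no cryogenic step and no precious metal. The ring closure is funnelled by the stable β-diketone enolate and has no leaving-group competition. On mechanistic dependability it is the better of the two plans.
- **Against:** A3 is at the wrong oxidation level and needs a separate dehydrogenation. A4 has two free hydroxyls, so the 2'-methoxy group would have to be installed on a chelated hydroxyl of the finished depside. Ring A would arrive as the separately made acid A5, whose carboxyl has both ortho positions occupied. That is the hindered esterification the chosen plan avoids.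
- **Comparison:** Structurally it solves only ring B. Its benzyl ester could be removed by hydrogenolysis, which is equal in mildness to acidolysis of a tert-butyl ester. The step count is roughly equal (two steps to A4, two or three to A5, then coupling, methylation and deprotection). The chosen plan is preferred for its ring B oxygen differentiation and its unhindered ester formation, not for length.

**Alternative 2:** Ring B is cut at C1'–C2' and C5'–C6'. Carbons C2' to C5' come from the diene A6, and C1' and C6' from the ynoate A7.

- **Forward key step:** A thermal [4+2] cycloaddition would join the unsubstituted diene terminus to the propyl-bearing β-carbon of A7 and the ketene acetal terminus to the α-carbon. Loss of one methoxy group as the alcohol, and of silicon on work-up, would give A8, which is the same compound as 5.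
- **In favour:** The whole ring, with 2'-methoxy and 4'-hydroxyl already told apart, comes from one step. Regiochemistry follows from the polarization of both partners, and no precious metal is needed.
- **Against:** A6 is hydrolytically labile and must be prepared and used fresh. A7 must also be made. A β-alkyl ynoate is a sluggish dienophile, so long heating would be needed, during which the diene can decompose.
- **Comparison:** As a source of 5 it is equal in operations to steps 1 to 3 and better in convergence. It is weaker in the predictability of each operation. It does not touch ring A or the ester bond, so it could replace steps 1 to 3 but not the key step.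

**Alternative 3:** Ring A is cut at C1–C2 and C5–C6. The dienophile is the aryl ynoate A9, made by esterifying 5 with an unhindered alkynoic acid, and the diene is again A6.

- **Forward key step:** The same polarity matching would place the methoxy-bearing carbon next to the ester carbon and the unsubstituted terminus on the pentyl-bearing carbon. Loss of a methoxy group and of silicon would give A10, with a 2-methoxy group and a free 4-hydroxyl.
- **In favour:** The ester is made before ring A exists, as in the chosen plan (equal). Ring A arrives with its ortho oxygen already methylated, leaving only the unchelated hydroxyl to alkylate (better). There is no enolizable polycarbonyl chain, so no pathway expels the aryloxide (better). The sequence 5, A9, A10, 15, 16 would be three steps shorter if A6 is counted separately (better).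
- **Against:** The β-alkyl ynoate would need sustained heating well above 100 °C. Under those conditions the activated aryl ester of A9 is exposed to the nucleophilic ketene acetal terminus of A6 and to the alcohol released on aromatization, either of which could take the acyl group off ring B. A6 would also be needed in excess.
- **Comparison:** Regiocontrol is as secure as in the aldol route. The thermal load is heavier than a room-temperature aromatization, and step economy favours the alternative. The chosen plan is preferred for its mild ring-forming conditions; Alternative 3 is the most serious competitor.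

Key step: step 8

Assumption: ring A is numbered C1 to C6 from the carbon bearing the ester carbonyl, ring B C1' to C6' from the carbon bearing the carboxyl, and the chain of 12 from its ester carbon; equivalents and concentrations are nominal planning values.

## Route

Step 1
Reactants: 1 2-methoxy-6-methylbenzoic acid
Product: 2 tert-butyl 2-methoxy-6-methylbenzoate
Conditions: tert-butyl 2,2,2-trichloroacetimidate (2 equiv), BF3·OEt2 (cat.), CH2Cl2/cyclohexane, rt
Reagents that add atoms: tert-butyl 2,2,2-trichloroacetimidate, CC(C)(C)OC(=N)C(Cl)(Cl)Cl
Why: Acid-catalysed tert-butyl esterification with a trichloroacetimidate alkylates the carboxyl oxygen, so the two ortho substituents that block attack at the carbonyl carbon do not matter.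

Step 2
Reactants: 2 tert-butyl 2-methoxy-6-methylbenzoate
Product: 3 tert-butyl 2-methoxy-6-propylbenzoate
Conditions: LiN(iPr)2 (1.2 equiv), THF, −78 °C; EtI (1.5 equiv), −78 → 0 °C
Reagents that add atoms: iodoethane, CCI
Why: Lateral lithiation of an ortho-toluate gives an ester-stabilized benzylic anion that is alkylated by SN2; the bulky, doubly flanked tert-butyl ester should suppress self-condensation, and the secondary benzylic position of 3 is less acidic, which disfavours a second alkylation.

Step 3
Reactants: 3 tert-butyl 2-methoxy-6-propylbenzoate
Product: 5 tert-butyl 4-hydroxy-2-methoxy-6-propylbenzoate, via pinacol arylboronate 4 (not isolated)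
Conditions: [Ir(OMe)(cod)]2 (1.5 mol %), dtbpy (3 mol %), B2pin2 (1.0 equiv), THF, 80 °C; evaporate; KHSO5 (as 2KHSO5·KHSO4·K2SO4), acetone/H2O, rt
Reagents that add atoms: potassium peroxymonosulfate (phenol oxygen), [K+].[O-]S(=O)(=O)OO; bis(pinacolato)diboron (boryl group of 4 only), CC1(C)OB(OC1(C)C)B1OC(C)(C)C(C)(C)O1
Why: One-pot iridium-catalysed C–H borylation and oxidation; the borylation is governed by sterics and should take C4', the only ring hydrogen without an ortho substituent, and peroxymonosulfate then converts the C–B bond into C–O at the same position.

Step 4
Reactants: 6 2,2,6-trimethyl-4H-1,3-dioxin-4-one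
Product: 7 2,2-dimethyl-6-(2-oxopropyl)-4H-1,3-dioxin-4-one
Conditions: LiN(SiMe3)2 (1.0 equiv), THF, −78 °C; AcCl (0.5 equiv), −78 °C; aq. NH4Cl
Reagents that add atoms: acetyl chloride, CC(=O)Cl
Why: Vinylogous Claisen acylation: γ-deprotonation gives the lithium dienolate, which is C-acylated at the exocyclic carbon; two equivalents of dienolate per acyl chloride are planned because the more acidic product consumes one.

Step 5
Reactants: 8 hexanoyl chloride
Product: 9 N-methoxy-N-methylhexanamide
Conditions: MeNH(OMe)·HCl (1.1 equiv), K2CO3 (2.5 equiv), EtOAc/H2O, 0 °C → rt
Reagents that add atoms: N,O-dimethylhydroxylamine hydrochloride, CNOC.Cl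
Why: Schotten–Baumann acylation of the hydroxylamine by the acid chloride.

Step 6
Reactants: 7 2,2-dimethyl-6-(2-oxopropyl)-4H-1,3-dioxin-4-one; 9 N-methoxy-N-methylhexanamide
Product: 10 6-(2,4-dioxononyl)-2,2-dimethyl-4H-1,3-dioxin-4-one
Conditions: 7 (1.6 equiv), LiN(iPr)2 (3.3 equiv), THF, −78 °C; 9 (1.0 equiv), −78 → −40 °C; 1 M HCl, 0 °C
Reagents that add atoms: none
Why: Claisen-type acylation of a β-dicarbonyl dianion: the second deprotonation occurs at the terminal methyl, which is the more nucleophilic site, and the chelated tetrahedral adduct of the Weinreb amide should prevent over-addition until the acidic quench.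

Step 7
Reactants: 10 6-(2,4-dioxononyl)-2,2-dimethyl-4H-1,3-dioxin-4-one; 5 tert-butyl 4-hydroxy-2-methoxy-6-propylbenzoate
Product: 12 4-(tert-butoxycarbonyl)-3-methoxy-5-propylphenyl 3,5,7-trioxododecanoate, via acylketene 11 (not isolated)
Conditions: 5 (1.5 equiv), dry toluene (0.3 M in 10), 110 °C, 45 min; evaporate; crude 12 used at once
Reagents that add atoms: none
Why: Thermal retro-hetero-Diels–Alder loss of acetone from the dioxinone gives the acylketene, and the phenol O–H adds across it to form the aryl β-keto ester; excess phenol at high concentration is used to favour this bimolecular capture, and the ester bond forms at a carbon with no ortho neighbours.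

Step 8
Reactants: 12 4-(tert-butoxycarbonyl)-3-methoxy-5-propylphenyl 3,5,7-trioxododecanoate
Product: 14 tert-butyl 4-(2,4-dihydroxy-6-pentylbenzoyloxy)-2-methoxy-6-propylbenzoate, via aldol adduct 13 (not isolated)
Conditions: Et3N (3 equiv), CH2Cl2 (0.05 M), 0 °C → rt; evaporate; AcOH (10 equiv), CH2Cl2, rt
Reagents that add atoms: none
Why: Triethylamine reversibly deprotonates the acidic methylenes of 12, and the enolate centred on chain C2, between the aryl ester and the C3 ketone, adds to the C7 ketone in an intramolecular aldol reaction that makes the ring A C1–C6 bond and gives the hydroxy-dione 13. The closure is 6-exo-trig at the C7 carbonyl and can proceed through the ester-enolate (enolexo) form of the doubly stabilized nucleophile, a mode that Baldwin's rules allow. E1cB loss of the tertiary hydroxyl, completed by the acetic acid treatment, and enolization of the C3 and C5 carbonyls then give the 2,4-dihydroxyarene, and aromatization makes the sequence irreversible. The closest known reaction type is the amine- or carbonate-promoted aldol cycloaromatization of alkyl 3,5,7-trioxoalkanoates generated from diketo-dioxinones, the difference here being an aryl ester in place of an alkyl ester. No stereocentre survives, because the two created in 13 are erased on aromatization. The selectivity needed is C2-to-C7 bond formation in preference to attack on the ester carbonyl by the C6 carbanion (Claisen closure to an acylphloroglucinol) or by the C5 enol oxygen (lactonization to a 4-hydroxy-2-pyranone), both of which would expel the aryloxide, and in preference to E1cB reversion to 11. It rests on four points: the ester carbonyl is deactivated by conjugation with the aryloxy oxygen and the C2 enolate while C7 is available as a ketone; the medium is aprotic and free of alkoxide, carbonate or methanol, so nothing external can transesterify; the base is weak and used cold, so the irreversible aldol–dehydration channel drains the reversible equilibria; and the excess of 5 carried over from step 7 can return any 11 to 12. Acetic acid is chosen over mineral acid, and triethylamine is removed with the solvent before it is added, so that the tert-butyl ester stays intact.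

Step 9
Reactants: 14 tert-butyl 4-(2,4-dihydroxy-6-pentylbenzoyloxy)-2-methoxy-6-propylbenzoate
Product: 15 tert-butyl 4-(2,4-dimethoxy-6-pentylbenzoyloxy)-2-methoxy-6-propylbenzoate
Conditions: MeI (6 equiv), K2CO3 (4 equiv), acetone, 56 °C
Reagents that add atoms: iodomethane, CI
Why: Williamson O-methylation of both phenols; the 4-hydroxyl should react quickly and the chelated 2-hydroxyl slowly, hence the excess and the reflux. The depside carbonyl is shielded by its two ortho substituents against carbonate and phenoxide, and the tert-butyl ester is inert.

Step 10
Reactants: 15 tert-butyl 4-(2,4-dimethoxy-6-pentylbenzoyloxy)-2-methoxy-6-propylbenzoate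
Product: 16 4-(2,4-dimethoxy-6-pentylbenzoyloxy)-2-methoxy-6-propylbenzoic acid
Conditions: CF3CO2H/CH2Cl2 (1:3), 0 °C → rt
Reagents that add atoms: none
Why: Acidolysis of the tert-butyl ester by alkyl–oxygen cleavage releases 2-methylpropene, while the aryl ester and aryl methyl ethers are inert to anhydrous acid. Every open ring position is flanked by two substituents, so Friedel–Crafts tert-butylation is sterically disfavoured.

## Compound list

1 | 2-methoxy-6-methylbenzoic acid | COc1cccc(C)c1C(=O)O | starting material
2 | tert-butyl 2-methoxy-6-methylbenzoate | COc1cccc(C)c1C(=O)OC(C)(C)C | intermediate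
3 | tert-butyl 2-methoxy-6-propylbenzoate | CCCc1cccc(OC)c1C(=O)OC(C)(C)C | intermediate
4 | tert-butyl 2-methoxy-6-propyl-4-(4,4,5,5-tetramethyl-1,3,2-dioxaborolan-2-yl)benzoate | CCCc1cc(B2OC(C)(C)C(C)(C)O2)cc(OC)c1C(=O)OC(C)(C)C | intermediate (not isolated)
5 | tert-butyl 4-hydroxy-2-methoxy-6-propylbenzoate | CCCc1cc(O)cc(OC)c1C(=O)OC(C)(C)C | intermediate
6 | 2,2,6-trimethyl-4H-1,3-dioxin-4-one | CC1=CC(=O)OC(C)(C)O1 | starting material
7 | 2,2-dimethyl-6-(2-oxopropyl)-4H-1,3-dioxin-4-one | CC(=O)CC1=CC(=O)OC(C)(C)O1 | intermediate
8 | hexanoyl chloride | CCCCCC(=O)Cl | starting material
9 | N-methoxy-N-methylhexanamide | CCCCCC(=O)N(C)OC | intermediate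
10 | 6-(2,4-dioxononyl)-2,2-dimethyl-4H-1,3-dioxin-4-one | CCCCCC(=O)CC(=O)CC1=CC(=O)OC(C)(C)O1 | intermediate
11 | dodec-1-ene-1,3,5,7-tetrone (acylketene) | CCCCCC(=O)CC(=O)CC(=O)C=C=O | intermediate (not isolated)
12 | 4-(tert-butoxycarbonyl)-3-methoxy-5-propylphenyl 3,5,7-trioxododecanoate (keto–enol mixture) | CCCCCC(=O)CC(=O)CC(=O)CC(=O)Oc1cc(CCC)c(C(=O)OC(C)(C)C)c(OC)c1 | intermediate
13 | tert-butyl 4-[(2-hydroxy-4,6-dioxo-2-pentylcyclohexane-1-carbonyl)oxy]-2-methoxy-6-propylbenzoate (racemic, mixture of diastereomers, both stereocentres lost in the same step) | CCCCCC1(O)CC(=O)CC(=O)C1C(=O)Oc1cc(CCC)c(C(=O)OC(C)(C)C)c(OC)c1 | intermediate (not isolated)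
14 | tert-butyl 4-(2,4-dihydroxy-6-pentylbenzoyloxy)-2-methoxy-6-propylbenzoate | CCCCCc1cc(O)cc(O)c1C(=O)Oc1cc(CCC)c(C(=O)OC(C)(C)C)c(OC)c1 | intermediate
15 | tert-butyl 4-(2,4-dimethoxy-6-pentylbenzoyloxy)-2-methoxy-6-propylbenzoate | CCCCCc1cc(OC)cc(OC)c1C(=O)Oc1cc(CCC)c(C(=O)OC(C)(C)C)c(OC)c1 | intermediate
16 | 4-(2,4-dimethoxy-6-pentylbenzoyloxy)-2-methoxy-6-propylbenzoic acid | CCCCCc1cc(OC)cc(OC)c1C(=O)Oc1cc(CCC)c(C(=O)O)c(OC)c1 | target

## Step count and least certain steps

Total: 10 steps. Longest linear sequence: 7 steps (steps 1, 2, 3, 7, 8, 9, 10, from 1 to 16).

**Step 8 (key step).** The most likely failure is expulsion of the ring B aryloxide, which is stabilized by its para ester. This could occur by lactonization of the C5 enol oxygen onto the ester carbonyl, by Claisen closure from C6, or by E1cB reversion to the ketene followed by internal capture, any of which may outrun the C2-to-C7 aldol. The fallback sets out from 5 and returns at 15; it takes ring A from the aromatic pool and makes the ester by acyl chloride chemistry. 1,3-Dimethoxy-5-pentylbenzene F1 would be formylated para to one methoxy group (POCl3, DMF; Vilsmeier–Haack) to 2,4-dimethoxy-6-pentylbenzaldehyde F2. Oxidation (NaClO2, NaH2PO4, 2-methylbut-2-ene; Pinnick) would give 2,4-dimethoxy-6-pentylbenzoic acid F3, the same acid as A5. Oxalyl chloride with catalytic DMF would give 2,4-dimethoxy-6-pentylbenzoyl chloride F4, which would acylate the sodium salt of 5 (NaH, THF) to give 15. That acylation is slow because of hindrance but irreversible.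

**Step 7.** The most likely failure is internal capture of ketene 11 by the enolized C5 oxygen, which competes with bimolecular addition of a phenol of reduced nucleophilicity. Prolonged heating would also let 12 revert to 11. The fallback sets out from 10 (with 5) and returns at 15; it aromatizes the dioxinone itself, where no leaving group is involved. Treatment of 10 with Et3N in CH2Cl2 should give 7-hydroxy-2,2-dimethyl-5-pentyl-4H-1,3-benzodioxin-4-one F5. MeI and K2CO3 would give 7-methoxy-2,2-dimethyl-5-pentyl-4H-1,3-benzodioxin-4-one F6. KOH in aqueous DMSO would open the acetonide to 2-hydroxy-4-methoxy-6-pentylbenzoic acid F7. Carbodiimide coupling with 5 (DCC, toluene) would give tert-butyl 4-(2-hydroxy-4-methoxy-6-pentylbenzoyloxy)-2-methoxy-6-propylbenzoate F8. Methylation of its remaining hydroxyl under the conditions of step 9 would give 15.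

**Step 6.** The most likely failure is low conversion, caused by proton transfer from the more acidic product to the dianion and by attack of amide base or dianion on the dioxinone carbonyl. The fallback sets out from 6 and 8 and returns at 10; it avoids strong base in the second acylation and makes step 5 unnecessary. The dienolate of 6 (LiN(SiMe3)2, THF, −78 °C) would be acylated with allyl 3-chloro-3-oxopropanoate to allyl 4-(2,2-dimethyl-4-oxo-4H-1,3-dioxin-6-yl)-3-oxobutanoate F9. Soft enolization (MgCl2, pyridine, CH2Cl2) and C-acylation with 8 would give allyl 2-[2-(2,2-dimethyl-4-oxo-4H-1,3-dioxin-6-yl)acetyl]-3-oxooctanoate F10. Pd(PPh3)4 with morpholine would remove the allyl group, and decarboxylation of the β-keto acid would give 10.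

**Step 9.** The most likely failure is incomplete etherification of the hydrogen-bonded ortho hydroxyl. The forcing basic conditions then needed could cause acyl transfer from the depside to carbonate or to the ring A phenoxide, or C-methylation of the resorcinol nucleus. The fallback sets out from 14 and returns at 15. It is a Mitsunobu etherification of both hydroxyls with methanol (PPh3, diisopropyl azodicarboxylate, THF, rt), which activates the alcohol instead of generating a free aryloxide and keeps the medium neutral. It makes no new compound (F0).

## Further compounds

F1 | step 8 | 1,3-dimethoxy-5-pentylbenzene | CCCCCc1cc(OC)cc(OC)c1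
F2 | step 8 | 2,4-dimethoxy-6-pentylbenzaldehyde | CCCCCc1cc(OC)cc(OC)c1C=O
F3 | step 8 | 2,4-dimethoxy-6-pentylbenzoic acid | CCCCCc1cc(OC)cc(OC)c1C(=O)O
F4 | step 8 | 2,4-dimethoxy-6-pentylbenzoyl chloride | CCCCCc1cc(OC)cc(OC)c1C(=O)Cl
F5 | step 7 | 7-hydroxy-2,2-dimethyl-5-pentyl-4H-1,3-benzodioxin-4-one | CCCCCc1cc(O)cc2OC(C)(C)OC(=O)c12
F6 | step 7 | 7-methoxy-2,2-dimethyl-5-pentyl-4H-1,3-benzodioxin-4-one | CCCCCc1cc(OC)cc2OC(C)(C)OC(=O)c12
F7 | step 7 | 2-hydroxy-4-methoxy-6-pentylbenzoic acid | CCCCCc1cc(OC)cc(O)c1C(=O)O
F8 | step 7 | tert-butyl 4-(2-hydroxy-4-methoxy-6-pentylbenzoyloxy)-2-methoxy-6-propylbenzoate | CCCCCc1cc(OC)cc(O)c1C(=O)Oc1cc(CCC)c(C(=O)OC(C)(C)C)c(OC)c1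
F9 | step 6 | allyl 4-(2,2-dimethyl-4-oxo-4H-1,3-dioxin-6-yl)-3-oxobutanoate | C=CCOC(=O)CC(=O)CC1=CC(=O)OC(C)(C)O1
F10 | step 6 | allyl 2-[2-(2,2-dimethyl-4-oxo-4H-1,3-dioxin-6-yl)acetyl]-3-oxooctanoate | CCCCCC(=O)C(C(=O)OCC=C)C(=O)CC1=CC(=O)OC(C)(C)O1
F0 | step 9 | none | none
A1 | alternative 1 | dibenzyl malonate | O=C(CC(=O)OCc1ccccc1)OCc1ccccc1
A2 | alternative 1 | (E)-hept-3-en-2-one | CCC/C=C/C(C)=O
A3 | alternative 1 | benzyl trans-2,4-dioxo-6-propylcyclohexane-1-carboxylate (racemic, one enantiomer drawn) | CCC[C@@H]1CC(=O)CC(=O)[C@H]1C(=O)OCc1ccccc1
A4 | alternative 1 | benzyl 2,4-dihydroxy-6-propylbenzoate | CCCc1cc(O)cc(O)c1C(=O)OCc1ccccc1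
A5 | alternative 1 | 2,4-dimethoxy-6-pentylbenzoic acid | CCCCCc1cc(OC)cc(OC)c1C(=O)O
A6 | alternative 2 | 1,1-dimethoxy-3-(trimethylsilyloxy)buta-1,3-diene | COC(OC)=CC(=C)O[Si](C)(C)C
A7 | alternative 2 | tert-butyl hex-2-ynoate | CCCC#CC(=O)OC(C)(C)C
A8 | alternative 2 | tert-butyl 4-hydroxy-2-methoxy-6-propylbenzoate (identical with 5) | CCCc1cc(O)cc(OC)c1C(=O)OC(C)(C)C
A9 | alternative 3 | 4-(tert-butoxycarbonyl)-3-methoxy-5-propylphenyl oct-2-ynoate | CCCCCC#CC(=O)Oc1cc(CCC)c(C(=O)OC(C)(C)C)c(OC)c1
A10 | alternative 3 | tert-butyl 4-(4-hydroxy-2-methoxy-6-pentylbenzoyloxy)-2-methoxy-6-propylbenzoate | CCCCCc1cc(O)cc(OC)c1C(=O)Oc1cc(CCC)c(C(=O)OC(C)(C)C)c(OC)c1
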